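(The data were computed on assumed constants, and the scatter is random.)

At the first reading of Thursday's run, 1.50 min in, open intermediate already stood at 24.7%, so I looked for the peak in this flask from rates read off that run.

| flask | starting material | partner | capture agent | remark | time |
|---|---|---|---|---|---|
| Thursday's | 0.28 M | 1.2 equiv | 0.55 M | run made earlier |  |
| flask | 0.55 M | 1.20 equiv | 0.550 M |  | 3.0 h |

- Thursday's (time / min: open intermediate / %, target / %): 1.50: 24.7, 0; 5.00: 29.7, 1.4; 8.00: 23.6, 1.9; 12.0: 17.2, 2.9; 20.0: 8.2, 4.8

(each reading ± 0.5 percentage points)

- the numbers in the tables scatter with a standard deviation of 0.5 percentage points
- steps thought possible: partner -> second intermediate; second intermediate + capture agent -> trapped intermediate; 2 second intermediate -> homo product; open intermediate -> decomposed reagent; starting material <-> open intermediate; open intermediate + second intermediate -> target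

- time up to 3.0 h at which open intermediate stands highest
- the amount of open intermediate, in percent of the starting material charged, at that time

I took the rate of fall from the tail, extrapolated that tail back to the start for an amplitude, and got the rate of rise from the shortfall at the first reading:

fall = 0.0858 /min

amplitude = 45.6%

rise = 0.724 /min

peak time = ln(rise/fall)/(rise − fall) = 0.0557 h

peak height = amplitude × (exp(−fall × time) − exp(−rise × time)) = 30.2%

This peak share, the highest percent that a rise and a fall at these rates allow, contains no concentration.

A slowing that might depend on the charge was the pseudo-first-order leak into target, which I read as 0.0120 /min. Scaled with the charge, I expected 0.0235 /min in this flask, still slower than the fall, so I kept the peak share unchanged.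

The forecast, slightly apart from my figures, gave 30.5% at 0.06 h, holding that “These first-order steps do not depend on concentration”.

The flask peaked at 30.3% at 0.0572 h, against my 30.2% at 0.0557 h.

    partner → second intermediate (k = 0.00160 /s)
    second intermediate + capture agent → trapped intermediate (k = 0.00570 /M/s)
    2 second intermediate → homo product (k = 0.00280 /M/s)
    open intermediate → decomposed reagent (k = 0.00320 /s)
    starting material ⇌ open intermediate (K = 1.00, k = 0.00460 /s)
    open intermediate + second intermediate → target (k = 0.00290 /M/s)

The neighbouring flask held 0.14 M of starting material, a quarter of this flask's charge, with the equivalents of partner and the time unchanged and 3.93 equiv of capture agent. The same reckoning scaled the leak to 0.00598 /min, far slower than the fall, and carried the peak share of 30.2% across. Open intermediate in that neighbouring flask peaked at 30.9%.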